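**Plan**

1. Retrosynthesis: both (Z)-hex-2-enoates are cut back to a triol (two O–acyl bonds; alkyne in place of each Z-alkene). The C3, C9 and C8 carbinol centres are traced to a keto sulfone, and ring A is opened at C1–C10 and C2–C3, with C1–C2 coming from phenyl vinyl sulfone. The C5–CH3, C5–C4 and C7–isopropenyl bonds of a cyclohexenone are cut last.
2. Forward: ring B is made first (cyclohexenone → 5-isopropenylcyclohexenone 5 → 3,5-disubstituted enone 9 → quaternary C5 in 10). Ring A is then closed in one pot by Michael addition and Dieckmann acylation (step 7). The oxygen pattern and the two esters are set on the trans-decalin.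
3. What makes step 7 possible: on ring B the C9 carbonyl makes C10 a carbon nucleophile, and the ester carbon C3 sits on C4, which hangs on quaternary C5. C10 (donor) and C3 (acceptor) are thus 1,4-related across C5–C4, and a two-carbon acceptor–donor unit closes the six-membered ring A. The sulfonyl group activates C2, then masks the C3 ketone as its enolate, and is removed in step 9.
4. Stereochemistry: C7 from the (R)-BINAP–rhodium conjugate addition; C5 by methyl addition trans to C7; C10 and C4 by equilibration (trans-decalin, equatorial methyl); C8 by axial hydroxylation of the C8 enolate; C9 and C3 by dissolving-metal reduction to the equatorial alcohols; both Z-alkenes by semihydrogenation.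

Key step: step 7

Remark: decalin compounds carry eremophilane numbering (ring A = C1–C2–C3–C4–C5–C10, ring B = C5–C6–C7–C8–C9–C10, C14 = methyl on C5, C15 = methyl on C4, isopropenyl on C7; β = face of the C5 methyl). Compounds 9, 10 and 12–17 are expected as mixtures of C4 epimers (14–16 also of C2 epimers); these converge in step 9.

Step 1
Reactants: 1 cyclohex-2-en-1-one; 2 4,4,5,5-tetramethyl-2-(prop-1-en-2-yl)-1,3,2-dioxaborolane
Product: 3 (R)-3-(prop-1-en-2-yl)cyclohexan-1-one
Conditions: [RhCl(C2H4)2]2 (1.5 mol%), (R)-BINAP (3.3 mol%), KOH (10 mol%), dioxane/H2O, 50 °C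
Reagents that add atoms: none
Why: Rhodium-catalysed asymmetric 1,4-addition of an alkenylboron reagent (Hayashi–Miyaura reaction), in which the (R)-BINAP complex should deliver the isopropenyl group to one face of the enone and so set C7, the centre from which all others are relayed.

Step 2
Reactants: 3
Product: 4 allyl (4R)-2-oxo-4-(prop-1-en-2-yl)cyclohexane-1-carboxylate (keto/enol forms, C1 epimers)
Conditions: NaH (2.2 equiv), diallyl carbonate (1.5 equiv), THF, 65 °C; aq. HCl work-up
Reagents that add atoms: diallyl carbonate C=CCOC(=O)OCC=C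
Why: Claisen-type C-acylation of the ketone enolate under equilibrating conditions should take place at the less hindered α-carbon remote from the isopropenyl-bearing carbon (the future C10), which marks that carbon for the regiospecific dehydrogenation that follows.

Step 3
Reactants: 4
Product: 5 (R)-5-(prop-1-en-2-yl)cyclohex-2-en-1-one
Conditions: Pd(OAc)2 (5 mol%), 1,2-bis(diphenylphosphino)ethane (5 mol%), MeCN, 80 °C
Reagents that add atoms: none
Why: Tsuji decarboxylation–dehydrogenation: zerovalent palladium ionises the allyl ester, CO2 is lost, and the palladium enolate formed at the former ester carbon undergoes β-hydride elimination to the 2-enone without touching C7.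

Step 4
Reactants: 6 methyl propanoate
Product: 7 1-methoxy-1-(trimethylsilyloxy)prop-1-ene (E/Z mixture)
Conditions: LiN(iPr)2, THF, −78 °C; Me3SiCl, −78 → 23 °C
Reagents that add atoms: chlorotrimethylsilane C[Si](C)(C)Cl
Why: Kinetic ester enolisation and O-silylation give the ketene silyl acetal, whose double-bond geometry is of no consequence because the carbon it delivers (C4) is equilibrated in step 9.

Step 5
Reactants: 5; 7
Product: 9 methyl 2-[(5R)-3-oxo-5-(prop-1-en-2-yl)cyclohex-1-en-1-yl]propanoate (C4 epimers), via silyl enol ether 8 (not isolated)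
Conditions: Me3SiOTf (3 mol%), CH2Cl2, −78 °C; solvent change; Pd(OAc)2 (1.05 equiv), MeCN, 23 °C
Reagents that add atoms: none
Why: Mukaiyama–Michael addition places the propanoate unit on C5 and leaves the ketone as a regiodefined silyl enol ether, so that Saegusa–Ito oxidation with divalent palladium should return the enone with its double bond toward the new substituent (C10=C5).

Step 6
Reactants: 9
Product: 10 methyl 2-[(1S,5R)-1-methyl-5-(prop-1-en-2-yl)-3-(trimethylsilyloxy)cyclohex-2-en-1-yl]propanoate (C4 epimers)
Conditions: MeMgBr (1.5 equiv), CuBr·SMe2 (5 mol%), Me3SiCl (2 equiv), HMPA (2 equiv), THF, −78 °C; Et3N, then pentane/aq. NaHCO3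
Reagents that add atoms: methylmagnesium bromide C[Mg]Br; chlorotrimethylsilane C[Si](C)(C)Cl
Why: Copper-catalysed, silyl chloride-accelerated conjugate addition of the methyl Grignard reagent should occur anti to the C7 isopropenyl group (the usual trans selectivity of 5-substituted cyclohexenones), setting quaternary C5, while silyl trapping outruns deprotonation at C4 and fixes the enolate at C10.

Step 7
Reactants: 10; 11 phenyl vinyl sulfone
Product: 14 4,5β-dimethyl-2-(phenylsulfonyl)-7α-(prop-1-en-2-yl)-10αH-decalin-3,9-dione (trans-fused; C2/C4 epimers), via potassium enolate 12 (not isolated), via sulfonyl carbanion 13 (not isolated)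
Conditions: KOtBu (1.0 equiv), THF, −78 → −40 °C; 11 (1.1 equiv), −78 → 0 °C; then KOMe (0.2 equiv), MeOH, 23 °C; AcOH
Reagents that add atoms: none
Why: Desilylation with KOtBu gives the regiodefined C10 potassium enolate 12, which adds to phenyl vinyl sulfone (Michael addition, C1–C10 bond); the α-sulfonyl carbanion 13 then attacks the C3 methyl ester (C2–C3 bond), and the released methoxide deprotonates the keto sulfone, which makes the sequence irreversible. The closest known reaction type is the Michael–Claisen (Michael–Dieckmann) annulation of an ester-bearing carbon nucleophile with a Michael acceptor, here with a vinyl sulfone as a traceless ethylene equivalent. Ring A, the only ring formed, closes by 6-exo-trig acyl substitution at C3. C10 is the new stereocentre that is kept: it lies α to the C9 ketone and is equilibrated by methoxide to the trans ring fusion (10α-H, with C1 and C4 both equatorial on ring B); C2 is removed in step 9, and C4 and C5 are not touched. The step needs the enolate to stay at C10 (a C8 enolate could only acylate C3 to a bridged dione) and the carbanion to cyclise before it adds to more acceptor; the first is secured by the silyl enol ether from step 6 and the absence of a proton source, the second by the six-membered transition state to the nearby ester and a near-stoichiometric amount of 11.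

Step 8
Reactants: 14
Product: 16 8α-hydroxy-4,5β-dimethyl-2-(phenylsulfonyl)-7α-(prop-1-en-2-yl)-10αH-decalin-3,9-dione (C2/C4 epimers), via dipotassium dianion 15 (not isolated)
Conditions: KN(SiMe3)2 (2.3 equiv), THF, −78 °C; 3-phenyl-2-(phenylsulfonyl)oxaziridine (1.1 equiv), −78 °C; AcOH
Reagents that add atoms: 3-phenyl-2-(phenylsulfonyl)oxaziridine O=S(=O)(c1ccccc1)N1OC1c1ccccc1
Why: The first equivalent of base removes the acidic C2–H and so masks the C3 ketone as a stabilised enolate, the second forms the kinetic C8 enolate of the C9 ketone, and this more nucleophilic enolate should be hydroxylated by the N-sulfonyloxaziridine through axial attack on the α face of the rigid trans-decalin, giving the axial 8α-hydroxyl cis to the equatorial isopropenyl group.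

Step 9
Reactants: 16
Product: 18 8α,9α-dihydroxy-4β,5β-dimethyl-7α-(prop-1-en-2-yl)-10αH-decalin-3-one, via keto diol epimers 17 (not isolated)
Conditions: Li (6 equiv), NH3/THF, −78 °C (16 added last); isoprene, then NH4Cl; NH3 evaporated; NaOMe (0.3 equiv), MeOH, 50 °C
Reagents that add atoms: none
Why: Dissolving-metal reduction cleaves the C2–S bond to a C3 enolate that resists further reduction, while the C9 ketone, flanked by the C8 alkoxide (a poor leaving group), is reduced under thermodynamic control to the equatorial 9α-alcohol, and methoxide then equilibrates the freed C3 ketone at C4 to the equatorial 4β-methyl epimer.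

Step 10
Reactants: 18
Product: 19 4β,5β-dimethyl-7α-(prop-1-en-2-yl)-10αH-decalin-3α,8α,9α-triol
Conditions: Li (8 equiv), NH3/THF, EtOH (6 equiv), −78 → −33 °C; NH4Cl
Reagents that add atoms: none
Why: Dissolving-metal reduction of the C3 ketone should give the thermodynamically favoured equatorial 3α-alcohol, whereas hydride reagents would enter from the α face (the β face being screened by the syn-axial C5 methyl) and give the axial epimer.

Step 11
Reactants: 19; 20 hex-2-ynoic acid
Product: 21 8α-hydroxy-4β,5β-dimethyl-7α-(prop-1-en-2-yl)-10αH-decalin-3α,9α-diyl bis(hex-2-ynoate)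
Conditions: 20 (2.2 equiv), N,N'-diisopropylcarbodiimide (2.4 equiv), DMAP (0.2 equiv), CH2Cl2, −20 → 0 °C
Reagents that add atoms: none
Why: Steglich esterification should acylate the two equatorial hydroxyls (C3, C9) ahead of the axial C8 hydroxyl, which is flanked by the isopropenyl group and, after the first acylation, by the C9 ester; the alkynoic acid is used so that the Z geometry can be set afterwards without isomerisation.

Step 12
Reactants: 21
Product: 22 (3R,4R,5R,7S,8R,9S,10R)-8α-hydroxy-4β,5β-dimethyl-7α-(prop-1-en-2-yl)-10αH-decalin-3α,9α-diyl bis[(Z)-hex-2-enoate] (CNP0420276.1)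
Conditions: H2 (1 atm), Pd/CaCO3 poisoned with Pb(OAc)2, quinoline, EtOAc, 23 °C
Reagents that add atoms: none
Why: Lindlar-type syn semihydrogenation of both conjugated alkynes should give the two (Z)-enoates, and the poisoned catalyst should leave the 1,1-disubstituted alkene untouched.

**Compound list**

1 | cyclohex-2-en-1-one | O=C1C=CCCC1 | starting material
2 | 4,4,5,5-tetramethyl-2-(prop-1-en-2-yl)-1,3,2-dioxaborolane | CC(=C)B1OC(C)(C)C(C)(C)O1 | starting material
3 | (R)-3-(prop-1-en-2-yl)cyclohexan-1-one | C=C(C)[C@@H]1CCCC(=O)C1 | intermediate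
4 | allyl (4R)-2-oxo-4-(prop-1-en-2-yl)cyclohexane-1-carboxylate (C1 epimers) | C=C(C)[C@@H]1CCC(C(=O)OCC=C)C(=O)C1 | intermediate
5 | (R)-5-(prop-1-en-2-yl)cyclohex-2-en-1-one | C=C(C)[C@@H]1CC=CC(=O)C1 | intermediate
6 | methyl propanoate | CCC(=O)OC | starting material
7 | 1-methoxy-1-(trimethylsilyloxy)prop-1-ene (E/Z mixture) | CC=C(OC)O[Si](C)(C)C | intermediate
8 | methyl 2-[(1R,5R)-5-(prop-1-en-2-yl)-3-(trimethylsilyloxy)cyclohex-2-en-1-yl]propanoate (1,5-trans; not isolated) | C=C(C)[C@@H]1C[C@@H](C(C)C(=O)OC)C=C(O[Si](C)(C)C)C1 | intermediate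
9 | methyl 2-[(5R)-3-oxo-5-(prop-1-en-2-yl)cyclohex-1-en-1-yl]propanoate (C4 epimers) | C=C(C)[C@@H]1CC(C(C)C(=O)OC)=CC(=O)C1 | intermediate
10 | methyl 2-[(1S,5R)-1-methyl-5-(prop-1-en-2-yl)-3-(trimethylsilyloxy)cyclohex-2-en-1-yl]propanoate (methyl trans to isopropenyl; C4 epimers) | C=C(C)[C@@H]1C[C@](C)(C(C)C(=O)OC)C=C(O[Si](C)(C)C)C1 | intermediate
11 | phenyl vinyl sulfone | C=CS(=O)(=O)c1ccccc1 | starting material
12 | potassium enolate of 10 after loss of the silyl group (C10=C9–O–K; not isolated) | C=C(C)[C@@H]1C[C@](C)(C(C)C(=O)OC)C=C([O-])C1.[K+] | intermediate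
13 | Michael adduct of 12 and 11, carbanion at C2 α to the sulfonyl group (not isolated) | C=C(C)[C@@H]1C[C@](C)(C(C)C(=O)OC)C(C[CH-]S(=O)(=O)c2ccccc2)C(=O)C1.[K+] | intermediate
14 | 4,5β-dimethyl-2-(phenylsulfonyl)-7α-(prop-1-en-2-yl)-10αH-decalin-3,9-dione (trans-fused; C2/C4 epimers) | C=C(C)[C@@H]1C[C@]2(C)C(C)C(=O)C(S(=O)(=O)c3ccccc3)C[C@H]2C(=O)C1 | intermediate
15 | dipotassium dianion of 14 (C2=C3 enolate and C8=C9 enolate; not isolated) | C=C(C)[C@@H]1C[C@]2(C)C(C)C([O-])=C(S(=O)(=O)c3ccccc3)C[C@H]2C([O-])=C1.[K+].[K+] | intermediate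
16 | 8α-hydroxy-4,5β-dimethyl-2-(phenylsulfonyl)-7α-(prop-1-en-2-yl)-10αH-decalin-3,9-dione (C2/C4 epimers) | C=C(C)[C@@H]1C[C@]2(C)C(C)C(=O)C(S(=O)(=O)c3ccccc3)C[C@H]2C(=O)[C@@H]1O | intermediate
17 | 8α,9α-dihydroxy-4,5β-dimethyl-7α-(prop-1-en-2-yl)-10αH-decalin-3-one (C4 epimers; not isolated) | C=C(C)[C@@H]1C[C@]2(C)C(C)C(=O)CC[C@H]2[C@H](O)[C@@H]1O | intermediate
18 | 8α,9α-dihydroxy-4β,5β-dimethyl-7α-(prop-1-en-2-yl)-10αH-decalin-3-one | C=C(C)[C@@H]1C[C@]2(C)[C@@H](C)C(=O)CC[C@H]2[C@H](O)[C@@H]1O | intermediate
19 | 4β,5β-dimethyl-7α-(prop-1-en-2-yl)-10αH-decalin-3α,8α,9α-triol | C=C(C)[C@@H]1C[C@]2(C)[C@@H](C)[C@H](O)CC[C@H]2[C@H](O)[C@@H]1O | intermediate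
20 | hex-2-ynoic acid | CCCC#CC(=O)O | starting material
21 | 8α-hydroxy-4β,5β-dimethyl-7α-(prop-1-en-2-yl)-10αH-decalin-3α,9α-diyl bis(hex-2-ynoate) | C=C(C)[C@@H]1C[C@]2(C)[C@@H](C)[C@H](OC(=O)C#CCCC)CC[C@H]2[C@H](OC(=O)C#CCCC)[C@@H]1O | intermediate
22 | (3R,4R,5R,7S,8R,9S,10R)-8α-hydroxy-4β,5β-dimethyl-7α-(prop-1-en-2-yl)-10αH-decalin-3α,9α-diyl bis[(Z)-hex-2-enoate] | C=C(C)[C@@H]1C[C@]2(C)[C@@H](C)[C@H](OC(=O)/C=C\CCC)CC[C@H]2[C@H](OC(=O)/C=C\CCC)[C@@H]1O | target

**Step count and risks**

Total step count: 12. Longest linear sequence: 11 steps (steps 1–3 and 5–12; step 4 is a side branch).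

Most likely to fail, first: step 7. The C10 enolate may lose its position by proton transfer before it meets the acceptor, after which a C8 enolate can acylate C3 to a bridged dione. The sulfonyl carbanion may add to a second molecule of 11 instead of closing the ring. The ring fusion may not settle as trans. The fallback sets out from 10 and returns at 14; it reverses the order of bond formation and brings in C1 as formaldehyde. Acylation of the side-chain ester of 10 with LiCH2SO2Ph (from methyl phenyl sulfone and n-BuLi, THF, −78 → 0 °C; dilute acid work-up, which also hydrolyses the silyl enol ether) should give 1-(phenylsulfonyl)-3-[(1S,5R)-1-methyl-3-oxo-5-(prop-1-en-2-yl)cyclohexyl]butan-2-one F1. Knoevenagel condensation of F1 with formaldehyde (piperidinium acetate, MeOH, 23 °C) should give 2-(phenylsulfonyl)-4-[(1S,5R)-1-methyl-3-oxo-5-(prop-1-en-2-yl)cyclohexyl]pent-1-en-3-one F2. F2 is not isolated: the enol of the C9 ketone adds through C10 to the new methylene group (intramolecular Michael addition; only C10 reaches it in a six-membered ring) and gives 14.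

Second: step 9. The C8 oxygen may be lost reductively from the α-ketol, the C–S bond may survive if the keto sulfone is deprotonated before it is reduced, and the C3 carbonyl may be reduced on quenching. The fallback sets out from 16 and returns at 18; it uses kinetic hydride and amalgam chemistry on a protected ketol. Silylation (Et3SiOTf, 2,6-lutidine, CH2Cl2, −78 °C) should give the 8α-triethylsilyl ether of 16 F3. NaH (1 equiv) masks the keto sulfone as its sodium enolate, and NaBH4 (THF/MeOH, −40 °C) should then reduce only the C9 ketone, anti to the axial C8–O bond (Felkin–Anh), to the 9α-alcohol F4. Al(Hg) in THF/H2O removes the sulfonyl group to give the 3-ketone 8-silyl ether F5. AcOH/THF/H2O cleaves the silyl ether to 17, and NaOMe in MeOH as in step 9 gives 18.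

Third: step 11. Site selectivity among the three secondary hydroxyls may be lost through acylation of the axial C8 hydroxyl, over-acylation, or acyl migration between O9 and O8. The fallback sets out from 19 and 20 and returns at 21; it is a stepwise, catalyst-controlled acylation. 20 is converted with (COCl)2 and catalytic DMF into hex-2-ynoyl chloride F6. With 2-aminoethyl diphenylborinate (10 mol%), iPr2NEt, MeCN, 0 °C, the cis-8,9-diol is activated as its borinate and should be acylated by F6 at the equatorial O9 to give the 9-mono(hex-2-ynoate) of 19 F7. Steglich esterification of F7 with 20 at the C3 hydroxyl then gives 21.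

**Further compounds**

F1 | step 7 | 1-(phenylsulfonyl)-3-[(1S,5R)-1-methyl-3-oxo-5-(prop-1-en-2-yl)cyclohexyl]butan-2-one (C4 epimers) | C=C(C)[C@@H]1C[C@](C)(C(C)C(=O)CS(=O)(=O)c2ccccc2)CC(=O)C1
F2 | step 7 | 2-(phenylsulfonyl)-4-[(1S,5R)-1-methyl-3-oxo-5-(prop-1-en-2-yl)cyclohexyl]pent-1-en-3-one (C4 epimers) | C=C(C)[C@@H]1C[C@](C)(C(C)C(=O)C(=C)S(=O)(=O)c2ccccc2)CC(=O)C1
F3 | step 9 | 4,5β-dimethyl-2-(phenylsulfonyl)-7α-(prop-1-en-2-yl)-8α-(triethylsilyloxy)-10αH-decalin-3,9-dione (C2/C4 epimers) | C=C(C)[C@@H]1C[C@]2(C)C(C)C(=O)C(S(=O)(=O)c3ccccc3)C[C@H]2C(=O)[C@@H]1O[Si](CC)(CC)CC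
F4 | step 9 | 9α-hydroxy-4,5β-dimethyl-2-(phenylsulfonyl)-7α-(prop-1-en-2-yl)-8α-(triethylsilyloxy)-10αH-decalin-3-one (C2/C4 epimers) | C=C(C)[C@@H]1C[C@]2(C)C(C)C(=O)C(S(=O)(=O)c3ccccc3)C[C@H]2[C@H](O)[C@@H]1O[Si](CC)(CC)CC
F5 | step 9 | 9α-hydroxy-4,5β-dimethyl-7α-(prop-1-en-2-yl)-8α-(triethylsilyloxy)-10αH-decalin-3-one (C4 epimers) | C=C(C)[C@@H]1C[C@]2(C)C(C)C(=O)CC[C@H]2[C@H](O)[C@@H]1O[Si](CC)(CC)CC
F6 | step 11 | hex-2-ynoyl chloride | CCCC#CC(=O)Cl
F7 | step 11 | 3α,8α-dihydroxy-4β,5β-dimethyl-7α-(prop-1-en-2-yl)-10αH-decalin-9α-yl hex-2-ynoate | C=C(C)[C@@H]1C[C@]2(C)[C@@H](C)[C@H](O)CC[C@H]2[C@H](OC(=O)C#CCCC)[C@@H]1O
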